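**Retrosynthetic overview**
1. C3–Br is installed last by electrophilic bromination of 5,7-dibromo-6-methoxyindole 7 at its most nucleophilic carbon.
2. N1–C7a: the pyrrole ring is closed by reductive C–H amination of β-nitrostyrene 4; the arene is symmetrical, so either ortho C–H gives the same indole.
3. C2–C3 (key C–C bond): the nitronate of nitromethane acts as a reversed-polarity C1 donor (aminomethyl/formyl anion equivalent) toward the aldehyde carbon of 1. Both carbons are natively electrophilic, and nitromethane supplies C2 and N1 together, so no ortho nitrogen handle is needed.
4. Ring order: the fully substituted benzene ring is bought intact (both bromines and the methoxy group in place); the pyrrole ring is the only ring formed, in step 2.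

Assumption: the target has no stereocentre (it is achiral), so "single enantiomer" is taken to mean the structure as drawn; the only stereo-element in the route is alkene geometry in the intermediates.

**Route**

Step 1
Reactants: 1 3,5-dibromo-4-methoxybenzaldehyde; 2 nitromethane
Product: 4 1,3-dibromo-2-methoxy-5-[(E)-2-nitroethenyl]benzene, via β-nitro alcohol 3 (not isolated)
Conditions: 2 (5 equiv), NH4OAc (0.5 equiv), AcOH, 100 °C
Reagents that add atoms: none
Why: Henry (nitroaldol) condensation in which the nitronate of 2, a reversed-polarity C1 donor (aminomethyl/formyl anion equivalent), attacks the electron-poor aldehyde carbon of 1, and E1cB dehydration of racemic 3 under the hot buffered conditions gives the conjugated E-alkene, so no stereocentre persists.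

Step 2
Reactants: 4 1,3-dibromo-2-methoxy-5-[(E)-2-nitroethenyl]benzene
Product: 7 5,7-dibromo-6-methoxy-1H-indole, via nitrosoalkene 5 (not isolated), via N-hydroxyindole 6 (not isolated)
Conditions: PdCl2(MeCN)2 (2 mol %), 1,10-phenanthroline (10 mol %), CO (20 bar), MeCN, 120 °C, no base
Reagents that add atoms: none
Why: Palladium/phenanthroline-catalysed reductive cyclization of a β-nitrostyrene with CO (a Cadogan–Sundberg-type deoxygenative C–H amination), in which CO removes one oxygen to give nitrosoalkene 5, whose Z form closes onto either of the two equivalent ortho C–H positions to give N-hydroxyindole 6, which a second CO deoxygenates to 7; base is omitted to limit nitroalkene oligomerization, the phosphine-free catalyst is expected to leave both C–Br bonds untouched, and no stereocentre is formed.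

Step 3
Reactants: 7 5,7-dibromo-6-methoxy-1H-indole
Product: 8 3,5,7-tribromo-6-methoxy-1H-indole
Conditions: NBS (1.0 equiv), DMF, 0 °C, dark
Reagents that add atoms: N-bromosuccinimide, BrN1C(=O)CCC1=O
Why: Electrophilic aromatic substitution at indole C3, the most nucleophilic position, with exactly one equivalent of NBS, while the only free benzenoid position (C4) is deactivated by the flanking bromine and C2 reacts only with excess reagent; no stereocentre is involved.

**Compound list**
1 | 3,5-dibromo-4-methoxybenzaldehyde | COc1c(Br)cc(C=O)cc1Br | starting material
2 | nitromethane | C[N+](=O)[O-] | starting material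
3 | 1-(3,5-dibromo-4-methoxyphenyl)-2-nitroethan-1-ol (racemic) | COc1c(Br)cc(C(O)C[N+](=O)[O-])cc1Br | intermediate
4 | 1,3-dibromo-2-methoxy-5-[(E)-2-nitroethenyl]benzene | COc1c(Br)cc(/C=C/[N+](=O)[O-])cc1Br | intermediate
5 | 1,3-dibromo-2-methoxy-5-[(Z)-2-nitrosoethenyl]benzene (reactive Z form, reached by E/Z equilibration) | COc1c(Br)cc(/C=C\N=O)cc1Br | intermediate
6 | 5,7-dibromo-6-methoxy-1H-indol-1-ol | COc1c(Br)cc2ccn(O)c2c1Br | intermediate
7 | 5,7-dibromo-6-methoxy-1H-indole | COc1c(Br)cc2cc[nH]c2c1Br | intermediate
8 | 3,5,7-tribromo-6-methoxy-1H-indole | COc1c(Br)cc2c(Br)c[nH]c2c1Br | target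

**Step count**
Total steps: 3. Longest linear sequence: 3.

**Steps most likely to fail, with fallbacks**

Step 2 (highest risk). β-Nitrostyrenes without an α-substituent give only modest yields in this cyclization because they oligomerize. The reacting C–H is also flanked by a bromine, and carbonylation at C–Br is conceivable. Fallback, setting out from 4 and returning at 7: give up the C–H amination and bring in the ring nitrogen by electrophilic nitration. Treating 4 with fuming HNO3 in H2SO4 at 0 °C should give 1,3-dibromo-2-methoxy-4-nitro-5-[(E)-2-nitroethenyl]benzene F1. The two open ring positions are equivalent, ortho to the alkenyl group and ortho/para to the bromines; the main danger is ipso attack at C–Br. Fe powder in AcOH at 80 °C then reduces both nitro groups, and the new aniline nitrogen condenses onto the side-chain carbon with loss of the side-chain nitrogen. This is the classical o,β-dinitrostyrene reductive cyclization, which tolerates aryl bromides, and it delivers 7 with the nitromethane carbon still serving as C2.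

Step 3. Free NH 3-bromoindoles can over-brominate at C2 or oxidize during isolation. Fallback, setting out from 7 and returning at 8: carry out the bromination on the carbamate. Boc2O with catalytic DMAP in MeCN gives tert-butyl 5,7-dibromo-6-methoxy-1H-indole-1-carboxylate F2. NBS in THF at room temperature gives tert-butyl 3,5,7-tribromo-6-methoxy-1H-indole-1-carboxylate F3, in which the electron-withdrawing group suppresses C2 attack and makes the product stable to chromatography. Mild methanolysis with K2CO3 in MeOH at 25–40 °C then releases 8.

Step 1 (lowest risk). Hot one-pot condensation can lead to tar or to a second nitromethane adding to 4. Fallback, setting out from 1 and returning at 4: separate addition from elimination. Catalytic Et3N in THF with 2 at 0 °C gives the nitro alcohol 3, isolated this time. MsCl and Et3N in CH2Cl2 at 0 °C convert it into 1-(3,5-dibromo-4-methoxyphenyl)-2-nitroethyl methanesulfonate F4, which undergoes E1cB elimination in the same flask to give 4 under cold, non-acidic conditions.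

**Further compounds**
F1 | step 2 | 1,3-dibromo-2-methoxy-4-nitro-5-[(E)-2-nitroethenyl]benzene | COc1c(Br)cc(/C=C/[N+](=O)[O-])c([N+](=O)[O-])c1Br
F2 | step 3 | tert-butyl 5,7-dibromo-6-methoxy-1H-indole-1-carboxylate | COc1c(Br)cc2ccn(C(=O)OC(C)(C)C)c2c1Br
F3 | step 3 | tert-butyl 3,5,7-tribromo-6-methoxy-1H-indole-1-carboxylate | COc1c(Br)cc2c(Br)cn(C(=O)OC(C)(C)C)c2c1Br
F4 | step 1 | 1-(3,5-dibromo-4-methoxyphenyl)-2-nitroethyl methanesulfonate | COc1c(Br)cc(C(OS(C)(=O)=O)C[N+](=O)[O-])cc1Br
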